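Its constants belong to no real substance, and the outcome is calculated.

Start from slowness: in this flask you need to know which passage is the slow one, the solid going into solution or the coupling that follows it.

solid substrate 0.025 M; coupling partner 0.0250 M; time 25 min

- how much target and crystals together there is at 25 min, in percent of the solid substrate charged
- concentration of dissolved substrate in solution at 6.0 min, in percent of saturation
- the change that raises the amount of target and crystals together at 25 min, in percent of the solid substrate charged most ("none" if none brings more than 2 percentage points) (amber / blue / ochre / teal / none)
- amount of target and crystals together at 25 min, in percent of the solid substrate charged, after amber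

- in percentages every species weighs as the solid substrate in it: one side product counts as two
- for target the crystals are counted in
- a doubled species enters its step squared and goes two at a time
- as a solid, counted per litre of solution: solid substrate, crystals
- at the start none of the solid substrate is in solution
- dissolved substrate means what is dissolved; the solid is not counted in it
- run time (flask): 25 min

- amber: doubling the dissolution coefficient of step 2, all else as stated
- blue: doubling the solubility in step 6, all else as stated
- ochre: doubling the amount of coupling partner, all else as stated
- teal: doubling the dissolution coefficient of step 6, all else as stated

    2 coupling partner → homo dimer (k1 = 0.476 L mol⁻¹ min⁻¹)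
    crystals ⇌ target, rate k2*(cs2 - [target]) while solid is left; crystals form when [target] > cs2 (cs2 = 3.8 mM, k2 = 0.515 min⁻¹)
    2 dissolved substrate → side product (k3 = 0.691 L mol⁻¹ min⁻¹)
    dissolved substrate + coupling partner → target (k4 = 1.15 L mol⁻¹ min⁻¹)
    coupling partner ⇌ dormant form (K5 = 7.8, k5 = 0.0218 min⁻¹)
    solid substrate ⇌ dissolved substrate, rate k6*(cs6 - [dissolved substrate]) while solid is left; crystals form when [dissolved substrate] > cs6 (cs6 = 14 mM, k6 = 1.56 min⁻¹)

Turn the question round. For a faster dissolution to pay, what the solution uses would have to approach what the solid can deliver. With dissolved substrate at its solubility, coupling and side product together use at the start

demand = 0.673 mM min⁻¹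

whereas the solid delivers into empty solution

supply = 21.8 mM min⁻¹

That is 32.4 times the demand, so, I expect [dissolved substrate] to stand near solubility, at 96.9% of it once the pool has filled while coupling partner is still as charged, and a little higher later as demand falls. So your question is the pace of coupling. Coupling partner then meets a steady pool, a pseudo-first-order loss:

coupling constant κ = 0.0161 min⁻¹

with the dormant form's forward step, λ = 0.0379 min⁻¹

Adding the pairing to homo dimer, with b = 2 × 0.476 L mol⁻¹ min⁻¹ and c the charged coupling partner, and integrating to time t gives the area under [coupling partner]:

J = ln(1 + b·c·(1 − e^(−λt))/λ)/b = 342 mM·min

The reach, κJ over the solid charged, is the share of target and crystals expected with the pool held at solubility: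

reach = 22.0%

Pool, side product and reach together ask 105% of the charge, so I expect the solid to give out near the end. Target is not consumed and crystals are counted, so I expect amber to add nothing. Doubled partner gives a reach of 38.6%. Blue, with the whole charge taken as dissolved, gives 35.2%, less than that, so I choose ochre.

The forecast gives 20.9% of target and crystals, 97.5% of saturation at 6.0 min, ochre as the best change and 20.9% after amber, its yield lower than my reach; its ground for the pool reads: “Dissolution is fast, so dissolved substrate sits just under saturation”.

The flask gives 20.9%, 97.5%, ochre and 20.9%; ochre adds 14 percentage points, blue 4 points, teal 0.56 points and amber 0 points.

In this flask the result is 0.951 of the reach. Now take the neighbouring flask with 0.015 M of coupling partner. At 25.0 min its dissolved substrate stands at 55.1% of the charge, with 6.31% still solid, so the same κ applies. The smaller charge gives a reach of 14.0%, and the same ratio brings that to 13.4%. That neighbouring flask ends with 13.4% of target and crystals together.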